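**Retrosynthetic overview**

1. The strategy rests on ring B: its C2' hydroxyl is ortho to the diaryl ether oxygen on C1', and the carboxyl carbon on C1 of ring A is ortho to the same ether oxygen on C6. O(C2') and the carboxyl carbon are therefore the two ends of a seven-membered lactone (C1, C=O, O, C2', C1', O, C6), a dibenzo[b,e][1,4]dioxepin-11-one (depsidone).
2. Target 14 ⇐ depsidone diacetate 13 (hydroxide opens the lactone and removes both acetates) ⇐ diacetoxy acid 12, by anodic joining of a carboxyl oxygen to C2'–H, so the C2' oxygen arrives last.
3. 12 ⇐ prenyl aldehyde 8 (aldehyde reduction, saponification, acetylation) ⇐ allyl phenol 6 (cross-metathesis) ⇐ allyl ether 5 (Claisen rearrangement puts the carbon chain on C3).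
4. 5 ⇐ phenol 3 + 2-fluoro-5-methylbenzaldehyde 4 (SNAr gives the C6–O–C1' ether at a ring B carbon with only one ortho substituent); 3 ⇐ mono-allylation of methyl 2,6-dihydroxybenzoate 1.
5. Ring order: both benzene rings are bought; the dioxepinone is the only ring formed (step 7) and it is opened again in step 8.

Key step: step 7

**Remarks.** The target has no stereocentre and no stereogenic double bond, so there is no enantiomer to select. Locants used below: ring A C1 (carboxyl), C2 (OH), C3 (prenyl), C6 (ether O); ring B C1' (ether O), C2' (OH), C4' (CH3), C6' (CH2OH). 3-Bromo-2-fluoro-5-methylbenzaldehyde and 2-bromo-5-methylbenzaldehyde appear only in fallbacks and are assumed to be purchasable.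

**Route**

Step 1
Reactants: 1 methyl 2,6-dihydroxybenzoate; 2 allyl bromide
Product: 3 methyl 2-hydroxy-6-(prop-2-enyloxy)benzoate
Conditions: K2CO3 (1.1 equiv), allyl bromide (1.05 equiv), acetone, reflux
Reagents that add atoms: none
Why: Williamson ether synthesis; with one equivalent of halide the reaction should stop at the mono-ether, because the remaining hydroxyl is held in a hydrogen bond to the ester carbonyl and is a poorer nucleophile.

Step 2
Reactants: 3 methyl 2-hydroxy-6-(prop-2-enyloxy)benzoate; 4 2-fluoro-5-methylbenzaldehyde
Product: 5 methyl 2-(2-formyl-4-methylphenoxy)-6-(prop-2-enyloxy)benzoate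
Conditions: K2CO3, DMF, 120 °C, N2
Reagents that add atoms: none
Why: Nucleophilic aromatic substitution (addition–elimination) of the fluoride ortho to the formyl group by the phenoxide of 3; the temperature stays well below that of the allyl ether Claisen rearrangement, and the ester is stable to dry carbonate.

Step 3
Reactants: 5 methyl 2-(2-formyl-4-methylphenoxy)-6-(prop-2-enyloxy)benzoate
Product: 6 methyl 6-(2-formyl-4-methylphenoxy)-2-hydroxy-3-(prop-2-enyl)benzoate
Conditions: Ph2O, 200 °C, Ar
Reagents that add atoms: none
Why: Aromatic Claisen rearrangement ([3,3]-sigmatropic shift, then tautomerisation); of the two ortho carbons of the allyloxy group, C1 carries the ester, so the allyl group should go to C3 and free the C2 hydroxyl.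

Step 4
Reactants: 6 methyl 6-(2-formyl-4-methylphenoxy)-2-hydroxy-3-(prop-2-enyl)benzoate; 7 2-methylbut-2-ene
Product: 8 methyl 6-(2-formyl-4-methylphenoxy)-2-hydroxy-3-(3-methylbut-2-enyl)benzoate
Conditions: second-generation Ru benzylidene metathesis catalyst (Grubbs II, 3 mol %), 2-methylbut-2-ene (large excess)/CH2Cl2, 35 °C, sealed vessel
Reagents that add atoms: none
Why: Olefin cross-metathesis of a terminal allyl arene with excess 2-methylbut-2-ene turns allyl into prenyl with loss of propene; the trisubstituted product alkene does not react further, and phenol, aldehyde and ester are tolerated by the catalyst.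

Step 5
Reactants: 8 methyl 6-(2-formyl-4-methylphenoxy)-2-hydroxy-3-(3-methylbut-2-enyl)benzoate
Product: 10 2-hydroxy-6-[2-(hydroxymethyl)-4-methylphenoxy]-3-(3-methylbut-2-enyl)benzoic acid, via hydroxymethyl methyl ester 9 (not isolated)
Conditions: NaBH4 (0.5 equiv), MeOH/THF, 0 °C; then aq. KOH (excess), 70 °C; then 1 M HCl to pH 3, 0 °C
Reagents that add atoms: potassium hydroxide, [K+].[OH-]
Why: Borohydride reduces the aryl aldehyde chemoselectively at 0 °C, and hydroxide then saponifies the methyl ester by acyl substitution in the same flask; the ester is flanked by two ortho groups and needs heat, which the alkene, the diaryl ether and the benzylic alcohol tolerate.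

Step 6
Reactants: 10 2-hydroxy-6-[2-(hydroxymethyl)-4-methylphenoxy]-3-(3-methylbut-2-enyl)benzoic acid
Product: 12 2-acetoxy-6-[2-(acetoxymethyl)-4-methylphenoxy]-3-(3-methylbut-2-enyl)benzoic acid, via mixed acetic anhydride 11 (not isolated)
Conditions: Ac2O (4 equiv), pyridine, DMAP (cat.), CH2Cl2, 0 °C to rt; then H2O/THF, rt
Reagents that add atoms: acetic anhydride, CC(=O)OC(C)=O
Why: DMAP-catalysed acylation esterifies the phenol and the benzylic alcohol; the carboxyl group is taken to the mixed anhydride, which water cleaves at its unhindered acetyl carbonyl in the quench, as in the preparation of acetylsalicylic acid, and fast O-acetylation of the alcohol keeps it from closing an eight-membered lactone.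

Step 7
Reactants: 12 2-acetoxy-6-[2-(acetoxymethyl)-4-methylphenoxy]-3-(3-methylbut-2-enyl)benzoic acid
Product: 13 1-acetoxy-6-(acetoxymethyl)-8-methyl-2-(3-methylbut-2-enyl)-11H-dibenzo[b,e][1,4]dioxepin-11-one
Conditions: graphite felt (+)/Pt (−), undivided cell, 2,6-lutidine (1 equiv), nBu4NBF4 (0.1 M), MeCN/HFIP, controlled potential at the foot of the carboxylate wave (located beforehand by cyclic voltammetry), about 2.2 F/mol, rt
Reagents that add atoms: none
Why: Proposed new method: the lutidinium carboxylate of 12 should give up one electron at the anode to form the aroyloxy radical, whose oxygen adds to the free ortho carbon C2' of ring B; the cyclohexadienyl radical so formed, with spin on the oxygen-bearing C1', gives up a second electron, and loss of the C2' proton restores ring B while the cathode turns the two protons into hydrogen. The closest known reaction type is the anodic or photocatalytic dehydrogenative lactonisation of biaryl-2-carboxylic acids to benzo[c]chromen-6-ones, which follows the same sequence of radical addition, oxidation and deprotonation but closes a six-membered ring. Here the one new ring, the seven-membered 1,4-dioxepinone, closes by 7-endo attack of the carboxyl oxygen on an arene carbon, and no stereocentre is formed. The step needs attack at C2' to win over 6-exo ipso attack at C1', which would break the ether bond and move the aryl group to the carboxyl oxygen (the known radical Smiles path of 2-aryloxybenzoic acids), and it needs the prenyl alkene, the 4'-methyl group and ring A to stay unoxidised. For the first, the acetoxymethyl group on C6' flanks C1' and should prefer the rotamer that turns it away from the carboxyl group, which places C2'–H next to the carboxyl oxygen as the only ortho carbon open to closure, while the acetoxy and aryloxy groups on both sides of the carboxyl group crowd the spiro transition state at C1'; this bias is an expectation, not a certainty, and is the main risk of the route. For the second, the potential is held at the carboxylate wave, which is expected to lie below the waves of the trisubstituted alkene and of the two alkyl aryl ether rings, and the acetate on O2 removes the easily oxidised phenol.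

Step 8
Reactants: 13 1-acetoxy-6-(acetoxymethyl)-8-methyl-2-(3-methylbut-2-enyl)-11H-dibenzo[b,e][1,4]dioxepin-11-one
Product: 14 2-hydroxy-6-[2-hydroxy-6-(hydroxymethyl)-4-methylphenoxy]-3-(3-methylbut-2-enyl)benzoic acid
Conditions: LiOH·H2O (excess), THF/H2O, 0 °C to rt; then 1 M HCl to pH 3, 0 °C
Reagents that add atoms: lithium hydroxide, [Li+].[OH-]
Why: Hydroxide opens the activated aryl ester of the lactone by acyl substitution, freeing the carboxylate and the C2' phenoxide, and cleaves the aryl and benzylic acetates in the same flask; the hydroxy acid set free on cold acidification should not close again without a dehydrating agent.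

**Compound list**

1 | methyl 2,6-dihydroxybenzoate | COC(=O)c1c(O)cccc1O | starting material
2 | allyl bromide (3-bromoprop-1-ene) | C=CCBr | starting material
3 | methyl 2-hydroxy-6-(prop-2-enyloxy)benzoate | COC(=O)c1c(O)cccc1OCC=C | intermediate
4 | 2-fluoro-5-methylbenzaldehyde | Cc1ccc(F)c(C=O)c1 | starting material
5 | methyl 2-(2-formyl-4-methylphenoxy)-6-(prop-2-enyloxy)benzoate | COC(=O)c1c(OCC=C)cccc1Oc1ccc(C)cc1C=O | intermediate
6 | methyl 6-(2-formyl-4-methylphenoxy)-2-hydroxy-3-(prop-2-enyl)benzoate | COC(=O)c1c(O)c(CC=C)ccc1Oc1ccc(C)cc1C=O | intermediate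
7 | 2-methylbut-2-ene | CC=C(C)C | starting material
8 | methyl 6-(2-formyl-4-methylphenoxy)-2-hydroxy-3-(3-methylbut-2-enyl)benzoate | COC(=O)c1c(O)c(CC=C(C)C)ccc1Oc1ccc(C)cc1C=O | intermediate
9 | methyl 2-hydroxy-6-[2-(hydroxymethyl)-4-methylphenoxy]-3-(3-methylbut-2-enyl)benzoate (formed in the flask in step 5) | COC(=O)c1c(O)c(CC=C(C)C)ccc1Oc1ccc(C)cc1CO | intermediate
10 | 2-hydroxy-6-[2-(hydroxymethyl)-4-methylphenoxy]-3-(3-methylbut-2-enyl)benzoic acid | CC(C)=CCc1ccc(Oc2ccc(C)cc2CO)c(C(=O)O)c1O | intermediate
11 | acetic 2-acetoxy-6-[2-(acetoxymethyl)-4-methylphenoxy]-3-(3-methylbut-2-enyl)benzoic anhydride (formed in the flask in step 6) | CC(C)=CCc1ccc(Oc2ccc(C)cc2COC(C)=O)c(C(=O)OC(C)=O)c1OC(C)=O | intermediate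
12 | 2-acetoxy-6-[2-(acetoxymethyl)-4-methylphenoxy]-3-(3-methylbut-2-enyl)benzoic acid | CC(C)=CCc1ccc(Oc2ccc(C)cc2COC(C)=O)c(C(=O)O)c1OC(C)=O | intermediate
13 | 1-acetoxy-6-(acetoxymethyl)-8-methyl-2-(3-methylbut-2-enyl)-11H-dibenzo[b,e][1,4]dioxepin-11-one | CC(C)=CCc1ccc2Oc3c(COC(C)=O)cc(C)cc3OC(=O)c2c1OC(C)=O | intermediate
14 | 2-hydroxy-6-[2-hydroxy-6-(hydroxymethyl)-4-methylphenoxy]-3-(3-methylbut-2-enyl)benzoic acid (CNP0140656.0) | CC(C)=CCc1ccc(Oc2c(O)cc(C)cc2CO)c(C(=O)O)c1O | target

**Totals**

Total step count: 8. Longest linear sequence: 8 steps (1 → 3 → 5 → 6 → 8 → 10 → 12 → 13 → 14).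

**Steps most likely to fail**

Step 7 (proposed new method). The carboxyl oxygen may close at the ipso carbon C1' instead of C2', after which the ether bond breaks and the aryl group migrates to the carboxyl oxygen. Over-oxidation of the prenyl alkene or of the benzylic positions of ring B, and decarboxylation of the aroyloxy radical, are further ways the material may be lost. The fallback brings the C2' oxygen in as a bromine by known chemistry; it sets out from phenol 3 and comes back to the route at the target 14. SNAr of 3 with 3-bromo-2-fluoro-5-methylbenzaldehyde (K2CO3, DMF, 100 °C) should give methyl 2-(2-bromo-6-formyl-4-methylphenoxy)-6-(prop-2-enyloxy)benzoate F1. Claisen rearrangement as in step 3 should give methyl 6-(2-bromo-6-formyl-4-methylphenoxy)-2-hydroxy-3-(prop-2-enyl)benzoate F2. Cross-metathesis with 7 as in step 4 should give methyl 6-(2-bromo-6-formyl-4-methylphenoxy)-2-hydroxy-3-(3-methylbut-2-enyl)benzoate F3. NaBH4 in MeOH at 0 °C should give methyl 6-[2-bromo-6-(hydroxymethyl)-4-methylphenoxy]-2-hydroxy-3-(3-methylbut-2-enyl)benzoate F4. Copper-catalysed hydroxylation of the aryl bromide (CuI, an 8-hydroxyquinoline or oxalamide ligand, KOH, DMSO/H2O, 100 °C), under which the methyl ester is saponified as well, followed by cold acidification, should then give 14. Copper is chosen over palladium here so that the aryl–metal species cannot close a dibenzofuran onto ring A.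

Step 2. The hydrogen-bonded, ortho-substituted phenoxide of 3 is a weak nucleophile and the fluoride is activated by a single formyl group, so substitution may be slow; forcing it may start the Claisen rearrangement early or cleave the ester. The fallback is a copper-catalysed Ullmann ether synthesis; it sets out from 3 and comes back at 5. Phenol 3 is coupled with 2-bromo-5-methylbenzaldehyde (CuI, picolinic acid, K3PO4, DMSO, 90 °C), a cross-coupling that does not depend on addition–elimination at the arene and is known to tolerate ortho-substituted phenols; no new compound is made (F0).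

Step 5. Acyl substitution at the ester carbonyl, which sits between two ortho substituents and next to a phenoxide, may stay incomplete, and forcing it raises the chance of decarboxylation on acidification. The fallback cleaves the other ester bond; it sets out from 9, isolated after the borohydride stage, and comes back at 10. Sodium ethanethiolate in DMF at 90 °C attacks the methyl carbon of the ester (SN2 dealkylation) and not the shielded carbonyl carbon, and cold acidification then gives 10; no new compound is made (F0).

**Further compounds**

F1 | step 7 | methyl 2-(2-bromo-6-formyl-4-methylphenoxy)-6-(prop-2-enyloxy)benzoate | COC(=O)c1c(OCC=C)cccc1Oc1c(Br)cc(C)cc1C=O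
F2 | step 7 | methyl 6-(2-bromo-6-formyl-4-methylphenoxy)-2-hydroxy-3-(prop-2-enyl)benzoate | COC(=O)c1c(O)c(CC=C)ccc1Oc1c(Br)cc(C)cc1C=O
F3 | step 7 | methyl 6-(2-bromo-6-formyl-4-methylphenoxy)-2-hydroxy-3-(3-methylbut-2-enyl)benzoate | COC(=O)c1c(O)c(CC=C(C)C)ccc1Oc1c(Br)cc(C)cc1C=O
F4 | step 7 | methyl 6-[2-bromo-6-(hydroxymethyl)-4-methylphenoxy]-2-hydroxy-3-(3-methylbut-2-enyl)benzoate | COC(=O)c1c(O)c(CC=C(C)C)ccc1Oc1c(Br)cc(C)cc1CO
F0 | step 2 | none | none
F0 | step 5 | none | none
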